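**Retrosynthetic overview**

1. Feature: the cyclohept-2-en-1-one ring, numbered C1 (C=O), C2 (bearing CH2OH), C3, C4, C5 (quaternary), C6 (enol-ester arm), C7 (acetonyl arm). C7–C1–C2–C3–C4 is the five-carbon unit of a 3-oxidopyrylium, C5–C6 is an E-trisubstituted geranyl alkene, and the C6 and C7 arms are the two halves of a cis-diol held in a six-membered tether ring.
2. Target ⇐ desilylation; E-enol senecioylation of the C6 aldehyde; NaIO4 cleavage of the tether diol (methyl ketone + aldehyde); C4 deoxygenation; SmI2 opening of the C7–O bridge with kinetic protonation at C7.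
3. ⇐ intramolecular (5+2) cycloaddition of the ylide from 6-acetoxypyranone 15, forming C4–C5 and C6–C7 and closing the seven-membered carbocycle and the six-membered tether ring together.
4. 15 ⇐ Achmatowicz rearrangement of a 2-furylcarbinol made from 2-lithiated furan-3-carboxylic acid and aldehyde 8; 8 ⇐ asymmetric epoxidation and inverting hydrolysis of trienol 4 ⇐ but-3-yn-1-ol + geranyl bromide.
5. Ring order: dioxolane (step 4), pyranone (step 9), carbocycle and tether ring together (step 11); the tether ring is opened again in step 16.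

Key step: step 11

Remark: the hydroxymethyl group is carried as its tert-butyldiphenylsilyl (TBDPS) ether so that it survives the acidic acetonide removal in step 15. Target locants C1–C7 are used for all ring compounds, and Diox = (4S,5R)-5-[(2E)-3,7-dimethylocta-2,6-dien-1-yl]-2,2,4-trimethyl-1,3-dioxolan-4-yl.

Assumption: the antipode of the bishydroxamic acid ligand in step 2 is chosen as the one that delivers the (2R,3R)-epoxide; both antipodes are accessible from the cyclohexane-1,2-diamine enantiomers.

**Route**

Step 1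
Reactants: 1 but-3-yn-1-ol; 2 geranyl bromide
Product: 4 (3E,6E)-3,7,11-trimethyldodeca-3,6,10-trien-1-ol, via E-alkenylalane 3 (not isolated)
Conditions: Me3Al (3 equiv), Cp2ZrCl2 (0.25 equiv), CH2Cl2, 0 °C to rt; then 2, Pd(PPh3)4 (3 mol%), THF, rt; aq. potassium sodium tartrate
Reagents that add atoms: trimethylaluminium, C[Al](C)C
Why: Zirconium-catalysed methylalumination of the terminal alkyne is a syn carbometalation that puts aluminium on the terminal carbon, and the E-alkenylalane should then undergo palladium-catalysed cross-coupling with the allylic bromide at its primary carbon with retention of both alkene geometries (the 1,4-diene synthesis from alkenylalanes and allylic halides).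

Step 2
Reactants: 4 (3E,6E)-3,7,11-trimethyldodeca-3,6,10-trien-1-ol
Product: 5 2-[(2R,3R)-3-[(2E)-3,7-dimethylocta-2,6-dien-1-yl]-2-methyloxiran-2-yl]ethan-1-ol
Conditions: VO(OiPr)3 (2 mol%), chiral N,N'-dihydroxy-N,N'-bis(diarylacetyl)-trans-cyclohexane-1,2-diamine ligand (4 mol%), cumene hydroperoxide (1.5 equiv), toluene, rt
Reagents that add atoms: cumene hydroperoxide, CC(C)(OO)c1ccccc1
Why: In this vanadium-catalysed asymmetric epoxidation of homoallylic alcohols the alkoxide binds vanadium, so oxygen should be delivered only to the 3,4-alkene, the chiral bishydroxamate sets both epoxide centres, and the E geometry is carried into the trans-epoxide.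

Step 3
Reactants: 5 2-[(2R,3R)-3-[(2E)-3,7-dimethylocta-2,6-dien-1-yl]-2-methyloxiran-2-yl]ethan-1-ol
Product: 6 (3S,4R,6E)-3,7,11-trimethyldodeca-6,10-diene-1,3,4-triol
Conditions: HClO4 (cat.), THF/H2O (3:1), 0 °C
Reagents that add atoms: water, O
Why: Acid-catalysed epoxide hydrolysis (borderline A-2 opening) lets water attack the tertiary carbon with inversion while the secondary C–O bond is untouched, which should give the anti (3S,4R) diol needed for a cis-dioxolane.

Step 4
Reactants: 6 (3S,4R,6E)-3,7,11-trimethyldodeca-6,10-diene-1,3,4-triol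
Product: 7 2-(Diox)ethan-1-ol
Conditions: 2,2-dimethoxypropane (1.5 equiv), PPTS (cat.), acetone, rt
Reagents that add atoms: 2,2-dimethoxypropane, COC(C)(C)OC
Why: Thermodynamic acetalisation should select the five-membered dioxolane on the vicinal tertiary/secondary diol, because the 1,3-dioxane through the primary hydroxyl would force a substituent of the quaternary carbon syn-axial to an acetal methyl; both carbinol centres are retained.

Step 5
Reactants: 7 2-(Diox)ethan-1-ol
Product: 8 2-(Diox)acetaldehyde
Conditions: Dess–Martin periodinane (1.3 equiv), NaHCO3, CH2Cl2, 0 °C to rt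
Reagents that add atoms: none
Why: Dess–Martin oxidation under bicarbonate buffer is neutral and fast, so the β-alkoxy aldehyde should not eliminate and the acetonide and alkenes are untouched.

Step 6
Reactants: 8 2-(Diox)acetaldehyde; 9 furan-3-carboxylic acid
Product: 11 2-[2-(Diox)-1-hydroxyethyl]furan-3-carboxylic acid (both carbinol epimers), via dilithiated furoate 10 (not isolated)
Conditions: LiN(iPr)2 (2.1 equiv), THF, −78 °C; then 8, −78 °C; aq. NaH2PO4
Reagents that add atoms: none
Why: Carboxylate-directed lithiation of furan-3-carboxylic acid with two equivalents of lithium amide occurs only at C2 (between the ring oxygen and the carboxylate), and the dianion adds 1,2 to the aldehyde; the new carbinol centre forms unselectively and is erased later in the ylide.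

Step 7
Reactants: 11 2-[2-(Diox)-1-hydroxyethyl]furan-3-carboxylic acid
Product: 12 2-(Diox)-1-[3-(hydroxymethyl)furan-2-yl]ethan-1-ol
Conditions: LiAlH4 (3 equiv), THF, 0 to 40 °C; aq. potassium sodium tartrate
Reagents that add atoms: none
Why: LiAlH4 reduces the carboxylic acid (or any lactone formed from it on standing) to the primary alcohol without touching the furan, the acetonide or the alkenes.

Step 8
Reactants: 12 2-(Diox)-1-[3-(hydroxymethyl)furan-2-yl]ethan-1-ol
Product: 13 1-[3-(TBDPS-oxymethyl)furan-2-yl]-2-(Diox)ethan-1-ol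
Conditions: TBDPSCl (1.05 equiv), imidazole, CH2Cl2, 0 °C
Reagents that add atoms: tert-butyl(chloro)diphenylsilane, CC(C)(C)[Si](Cl)(c1ccccc1)c1ccccc1
Why: The bulky silyl chloride should silylate the primary hydroxyl far faster than the secondary furyl carbinol, which must stay free to direct step 9.

Step 9
Reactants: 13 1-[3-(TBDPS-oxymethyl)furan-2-yl]-2-(Diox)ethan-1-ol
Product: 14 4-(TBDPS-oxymethyl)-2-(Diox-methyl)-6-hydroxy-2H-pyran-3(6H)-one (mixture at C2 and C6 of the pyranone)
Conditions: VO(acac)2 (5 mol%), t-BuOOH (1.5 equiv), CH2Cl2, 0 °C to rt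
Reagents that add atoms: tert-butyl hydroperoxide, CC(C)(C)OO
Why: Achmatowicz rearrangement: the vanadium alkylperoxide is bound by the carbinol hydroxyl and oxidises the adjacent furan double bond, the ring-opened ene-dione closes through the carbinol oxygen to the 6-hydroxypyranone, and the remote trisubstituted alkenes, which have no directing hydroxyl, should be left alone.

Step 10
Reactants: 14 4-(TBDPS-oxymethyl)-2-(Diox-methyl)-6-hydroxy-2H-pyran-3(6H)-one
Product: 15 6-acetoxy-4-(TBDPS-oxymethyl)-2-(Diox-methyl)-2H-pyran-3(6H)-one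
Conditions: Ac2O, pyridine, DMAP (cat.), CH2Cl2, 0 °C
Reagents that add atoms: acetic anhydride, CC(=O)OC(C)=O
Why: Acetylation of the hemiacetal hydroxyl installs the leaving group for ylide formation; both pyranone centres are mixtures and are lost in step 11.

Step 11
Reactants: 15 6-acetoxy-4-(TBDPS-oxymethyl)-2-(Diox-methyl)-2H-pyran-3(6H)-one
Product: 17 oxygen-bridged tetracyclic cycloadduct (4R,5R,6R,7R; acetal-bearing carbons S at C–CH3 and R at CH), via oxidopyrylium ylide 16 (not isolated)
Conditions: iPr2NEt (3 equiv), MeCN (0.01 M), 70 °C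
Reagents that add atoms: none
Why: The amine removes the proton at C2 of the pyranone (C7 of the target) and acetate leaves from C6, giving the 3-oxidopyrylium 16, whose termini add suprafacially to the tethered alkene in a concerted, thermally allowed (5+2) cycloaddition; the closest known reaction is the intramolecular oxidopyrylium–alkene cycloaddition of 6-acetoxypyranones that carry the alkenyl chain on the carbon next to the ketone. The seven-membered carbocycle is closed by the cycloaddition itself (new bonds C4–C5 and C6–C7, the former ring oxygen remaining as the C7–O–C4 bridge), and the six-membered tether ring is closed in the same event through the C6–C7 bond in a fused, exo mode, since the four-atom tether can only reach across the oxygen edge of the ylide. C5 and C6 are set by suprafacial addition to the E-alkene (methyl cis to the tether CH2, so both exo, homoprenyl endo) and C4 and C7 by the bridge, all four relative to one another. The step needs selection between the two faces of the planar ylide, and the cis-dioxolane should provide it: in the chair-like forming ring that leads to 17 the tertiary methyl is equatorial and only one acetal oxygen is axial, whereas addition to the other face needs the methyl axial and pointing at the pyrylium oxygen plus an axial C–O bond. Regiochemistry is fixed by the tether, the unactivated trisubstituted alkene is tolerated because the reaction is intramolecular and helped by the quaternary acetal carbon (Thorpe–Ingold effect), and high dilution suppresses ylide dimerisation.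

Step 12
Reactants: 17 oxygen-bridged tetracyclic cycloadduct
Product: 19 cis-fused bicyclic 4-hydroxy enone (4R,5R,6S,7R; H6 and H7 cis; acetonide intact), via samarium enolate 18 (not isolated)
Conditions: SmI2 (2.5 equiv), THF, −78 °C; then 2,6-di-tert-butyl-4-methylphenol (3 equiv), −78 °C; aq. NH4Cl
Reagents that add atoms: none
Why: SmI2 reduction of an α-alkoxy ketone: two single-electron transfers to the carbonyl expel the C7 oxygen (held nearly perpendicular to the carbonyl plane) as the C4 alkoxide and leave ring-fusion enolate 18, whose kinetic protonation by the hindered phenol should occur on the face away from the departed oxygen, that face being screened by the C5 methyl and the axial acetal oxygen, so that H6 and H7 end up cis as in the kinetic ketonisation of ring-fusion enols of 1-decalone type.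

Step 13
Reactants: 19 cis-fused bicyclic 4-hydroxy enone
Product: 20 C4 acetate of 19
Conditions: Ac2O, DMAP (cat.), pyridine, CH2Cl2, rt
Reagents that add atoms: acetic anhydride, CC(=O)OC(C)=O
Why: DMAP-catalysed acetylation turns the neopentyl allylic C4 hydroxyl into a leaving group for the vinylogous reduction; C7 should not be enolised under these conditions.

Step 14
Reactants: 20 C4 acetate of 19
Product: 23 cis-fused bicyclic enone with C4H2 (5S,6S,7R; acetonide intact), via samarium dienolate 21 (not isolated), via deconjugated ketone 22 (not isolated)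
Conditions: SmI2 (2.5 equiv), THF/MeOH (10:1), −78 °C; aq. NH4Cl; then DBU (0.1 equiv), CH2Cl2, 0 °C
Reagents that add atoms: none
Why: SmI2 reduction of a γ-acyloxy enone (the vinylogous α-heterosubstituted ketone cleavage) expels acetate to give dienolate 21, methanol protonates it mainly at C2 to give the β,γ-unsaturated ketone 22, and catalytic DBU removes the doubly activated C2 proton and returns it at C4 to give the conjugated trisubstituted enone, which should be much faster than enolisation toward the hindered ring-fusion C7.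

Step 15
Reactants: 23 cis-fused bicyclic enone with C4H2
Product: 24 cis-diol from 23 (tertiary carbinol S, secondary carbinol R)
Conditions: AcOH/THF/H2O (3:1:1), 45 °C
Reagents that add atoms: none
Why: Aqueous acetic acid hydrolyses the isopropylidene acetal while the tert-butyldiphenylsilyl ether, the enone and the isolated alkene should be stable to it.

Step 16
Reactants: 24 cis-diol from 23
Product: 25 [(5S,6S,7R)-2-(TBDPS-oxymethyl)-5-methyl-5-(4-methylpent-3-en-1-yl)-1-oxo-7-(2-oxopropyl)cyclohept-2-en-6-yl]acetaldehyde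
Conditions: NaIO4 (1.5 equiv), THF/H2O (2:1), 0 °C to rt
Reagents that add atoms: none
Why: Malaprade glycol cleavage of the cis-diol through a cyclic periodate ester turns the tertiary carbinol carbon into the methyl ketone of the C7 acetonyl arm and the secondary one into the aldehyde of the C6 arm, opening the tether ring without touching C6 or C7.

Step 17
Reactants: 25 keto aldehyde
Product: 26 (E)-2-[(5S,6S,7R)-2-(TBDPS-oxymethyl)-5-methyl-5-(4-methylpent-3-en-1-yl)-1-oxo-7-(2-oxopropyl)cyclohept-2-en-6-yl]ethenyl 3-methylbut-2-enoate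
Conditions: 3-methylbut-2-enoic anhydride (3 equiv), Et3N (4 equiv), DMAP (0.2 equiv), THF, rt to 40 °C
Reagents that add atoms: 3-methylbut-2-enoic anhydride, CC(C)=CC(=O)OC(=O)C=C(C)C
Why: Amine/DMAP-mediated enol acylation: only the aldehyde should be enolised by triethylamine in the presence of the acylpyridinium, and O-acylation of the enolate whose oxygen is anti to the bulky ring carbon should give the E enol ester; the anhydride is used instead of the acid chloride to avoid vinylketene formation and deconjugation of the senecioyl group.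

Step 18
Reactants: 26 silyl-protected enol ester
Product: 27 (E)-2-[(5S,6S,7R)-2-(hydroxymethyl)-5-methyl-5-(4-methylpent-3-en-1-yl)-1-oxo-7-(2-oxopropyl)cyclohept-2-en-6-yl]ethenyl 3-methylbut-2-enoate (CNP0247522.1)
Conditions: HF·pyridine, pyridine, THF, 0 °C to rt
Reagents that add atoms: none
Why: Fluoride-mediated silyl ether cleavage with pyridine-buffered HF·pyridine is non-basic, so the enol ester, the enone and the C7 centre should be preserved.

**Compound list**

1 | but-3-yn-1-ol | OCCC#C | starting material
2 | geranyl bromide, (2E)-1-bromo-3,7-dimethylocta-2,6-diene | BrC/C=C(\C)CCC=C(C)C | starting material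
3 | [(1E)-4-(dimethylalumanyloxy)-2-methylbut-1-en-1-yl]dimethylalumane | C/C(CCO[Al](C)C)=C\[Al](C)C | intermediate (not isolated)
4 | (3E,6E)-3,7,11-trimethyldodeca-3,6,10-trien-1-ol | OCC/C(C)=C/C/C=C(\C)CCC=C(C)C | intermediate
5 | 2-[(2R,3R)-3-[(2E)-3,7-dimethylocta-2,6-dien-1-yl]-2-methyloxiran-2-yl]ethan-1-ol | OCC[C@@]1(C)O[C@@H]1C/C=C(\C)CCC=C(C)C | intermediate
6 | (3S,4R,6E)-3,7,11-trimethyldodeca-6,10-diene-1,3,4-triol | OCC[C@](C)(O)[C@H](O)C/C=C(\C)CCC=C(C)C | intermediate
7 | 2-[(4S,5R)-5-[(2E)-3,7-dimethylocta-2,6-dien-1-yl]-2,2,4-trimethyl-1,3-dioxolan-4-yl]ethan-1-ol | OCC[C@]1(C)OC(C)(C)O[C@@H]1C/C=C(\C)CCC=C(C)C | intermediate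
8 | 2-[(4S,5R)-5-[(2E)-3,7-dimethylocta-2,6-dien-1-yl]-2,2,4-trimethyl-1,3-dioxolan-4-yl]acetaldehyde | O=CC[C@]1(C)OC(C)(C)O[C@@H]1C/C=C(\C)CCC=C(C)C | intermediate
9 | furan-3-carboxylic acid | OC(=O)c1ccoc1 | starting material
10 | lithium 2-lithiofuran-3-carboxylate | [Li]OC(=O)c1ccoc1[Li] | intermediate (not isolated)
11 | 2-[2-(Diox)-1-hydroxyethyl]furan-3-carboxylic acid, both carbinol epimers | OC(=O)c1ccoc1C(O)C[C@]2(C)OC(C)(C)O[C@@H]2C/C=C(\C)CCC=C(C)C | intermediate
12 | 2-(Diox)-1-[3-(hydroxymethyl)furan-2-yl]ethan-1-ol | OCc1ccoc1C(O)C[C@]2(C)OC(C)(C)O[C@@H]2C/C=C(\C)CCC=C(C)C | intermediate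
13 | 1-[3-[(tert-butyldiphenylsilyloxy)methyl]furan-2-yl]-2-(Diox)ethan-1-ol | CC(C)(C)[Si](c1ccccc1)(c1ccccc1)OCc1ccoc1C(O)C[C@]2(C)OC(C)(C)O[C@@H]2C/C=C(\C)CCC=C(C)C | intermediate
14 | 4-[(tert-butyldiphenylsilyloxy)methyl]-2-(Diox-methyl)-6-hydroxy-2H-pyran-3(6H)-one | OC1C=C(CO[Si](c2ccccc2)(c2ccccc2)C(C)(C)C)C(=O)C(O1)C[C@]3(C)OC(C)(C)O[C@@H]3C/C=C(\C)CCC=C(C)C | intermediate
15 | 6-acetoxy-4-[(tert-butyldiphenylsilyloxy)methyl]-2-(Diox-methyl)-2H-pyran-3(6H)-one | CC(=O)OC1C=C(CO[Si](c2ccccc2)(c2ccccc2)C(C)(C)C)C(=O)C(O1)C[C@]3(C)OC(C)(C)O[C@@H]3C/C=C(\C)CCC=C(C)C | intermediate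
16 | 4-[(tert-butyldiphenylsilyloxy)methyl]-2-(Diox-methyl)pyrylium-3-olate | [O-]c1c(CO[Si](c2ccccc2)(c2ccccc2)C(C)(C)C)cc[o+]c1C[C@]3(C)OC(C)(C)O[C@@H]3C/C=C(\C)CCC=C(C)C | intermediate (not isolated)
17 | oxygen-bridged tetracycle: cyclohept-2-en-1-one C1–C7 with an ether oxygen joining C4 and C7; 2-(TBDPS-oxymethyl); 5-methyl (exo) and 5-(4-methylpent-3-en-1-yl) (endo); C7 and C6 joined through CH2–C(CH3)(O)–CH(O)–CH2 with the two oxygens as a cis-acetonide; (4R,5R,6R,7R), acetal-bearing carbons S and R | [C@]123C(=O)C(CO[Si](c5ccccc5)(c5ccccc5)C(C)(C)C)=C[C@@H](O2)[C@](C)(CCC=C(C)C)[C@H]1C[C@H]4OC(C)(C)O[C@@]4(C)C3 | intermediate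
18 | bis(diiodosamarium) derivative: C7=C1 enolate and C4 alkoxide of the opened cycloadduct | C13=C(O[Sm](I)I)C(CO[Si](c5ccccc5)(c5ccccc5)C(C)(C)C)=C[C@@H](O[Sm](I)I)[C@](C)(CCC=C(C)C)[C@H]1C[C@H]4OC(C)(C)O[C@@]4(C)C3 | intermediate (not isolated)
19 | cis-fused bicyclic hydroxy enone: as 17 without the ether bridge, 4-hydroxy, H at C7; (4R,5R,6S,7R) | [C@H]13C(=O)C(CO[Si](c5ccccc5)(c5ccccc5)C(C)(C)C)=C[C@@H](O)[C@](C)(CCC=C(C)C)[C@H]1C[C@H]4OC(C)(C)O[C@@]4(C)C3 | intermediate
20 | C4 acetate of 19 | [C@H]13C(=O)C(CO[Si](c5ccccc5)(c5ccccc5)C(C)(C)C)=C[C@@H](OC(C)=O)[C@](C)(CCC=C(C)C)[C@H]1C[C@H]4OC(C)(C)O[C@@]4(C)C3 | intermediate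
21 | diiodosamarium dienolate (C1–O, C1=C2, C3=C4) | [C@H]13C(O[Sm](I)I)=C(CO[Si](c5ccccc5)(c5ccccc5)C(C)(C)C)C=C[C@](C)(CCC=C(C)C)[C@H]1C[C@H]4OC(C)(C)O[C@@]4(C)C3 | intermediate (not isolated)
22 | β,γ-unsaturated ketone (C3=C4, H at C2, both C2 epimers) | [C@H]13C(=O)C(CO[Si](c5ccccc5)(c5ccccc5)C(C)(C)C)C=C[C@](C)(CCC=C(C)C)[C@H]1C[C@H]4OC(C)(C)O[C@@]4(C)C3 | intermediate (not isolated)
23 | cis-fused bicyclic enone with C4H2; (5S,6S,7R); acetonide intact | [C@H]13C(=O)C(CO[Si](c5ccccc5)(c5ccccc5)C(C)(C)C)=CC[C@](C)(CCC=C(C)C)[C@H]1C[C@H]4OC(C)(C)O[C@@]4(C)C3 | intermediate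
24 | cis-diol from 23 (tertiary carbinol S, secondary carbinol R) | [C@H]13C(=O)C(CO[Si](c5ccccc5)(c5ccccc5)C(C)(C)C)=CC[C@](C)(CCC=C(C)C)[C@H]1C[C@@H](O)[C@](O)(C)C3 | intermediate
25 | [(5S,6S,7R)-2-[(tert-butyldiphenylsilyloxy)methyl]-5-methyl-5-(4-methylpent-3-en-1-yl)-1-oxo-7-(2-oxopropyl)cyclohept-2-en-6-yl]acetaldehyde | CC(=O)C[C@H]1C(=O)C(CO[Si](c2ccccc2)(c2ccccc2)C(C)(C)C)=CC[C@](C)(CCC=C(C)C)[C@H]1CC=O | intermediate
26 | (E)-2-[(5S,6S,7R)-2-[(tert-butyldiphenylsilyloxy)methyl]-5-methyl-5-(4-methylpent-3-en-1-yl)-1-oxo-7-(2-oxopropyl)cyclohept-2-en-6-yl]ethenyl 3-methylbut-2-enoate | CC(=O)C[C@H]1C(=O)C(CO[Si](c2ccccc2)(c2ccccc2)C(C)(C)C)=CC[C@](C)(CCC=C(C)C)[C@H]1/C=C/OC(=O)C=C(C)C | intermediate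
27 | (E)-2-[(5S,6S,7R)-2-(hydroxymethyl)-5-methyl-5-(4-methylpent-3-en-1-yl)-1-oxo-7-(2-oxopropyl)cyclohept-2-en-6-yl]ethenyl 3-methylbut-2-enoate | CC(=O)C[C@H]1C(=O)C(CO)=CC[C@](C)(CCC=C(C)C)[C@H]1/C=C/OC(=O)C=C(C)C | target

**Step count**

Total: 18 steps. Longest linear sequence: 18 steps, from but-3-yn-1-ol; geranyl bromide and furan-3-carboxylic acid enter as purchased.

**Steps most likely to fail**

Step 11. The acetonide may not discriminate well enough between the two faces of the ylide, or addition to the trisubstituted alkene may be slow enough for ylide dimerisation to take over. The fallback moves to catalyst control, sets out from 14 and returns at 17. Hemiacetal 14 would be acylated with 4-(methylsulfanyl)benzoyl chloride (pyridine, DMAP) to give 6-[4-(methylsulfanyl)benzoyloxy]-4-(TBDPS-oxymethyl)-2-(Diox-methyl)-2H-pyran-3(6H)-one F1. F1 would then be cyclised with a chiral primary amine–thiourea catalyst, achiral N,N'-bis[3,5-bis(trifluoromethyl)phenyl]thiourea as anion binder and AcOH in toluene. Condensation of the amine with the ketone gives an aminopyrylium held in a chiral ion pair; the catalyst antipode that reinforces the acetonide bias would be used, and hydrolysis of the iminium on work-up gives 17.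

Step 12. Protonation of the ring-fusion enolate may occur on the face the oxygen has just left (internal proton return from the neighbouring alkoxide), giving the more stable trans-fused C7 epimer. The fallback replaces substrate control by reagent control, sets out from 17 and returns at 19. After the SmI2 cleavage the enolate 18 would be intercepted with Me3SiCl/Et3N to give the bis(trimethylsilyl) compound F2 (C7=C1 trimethylsilyl dienol ether with the C4 trimethylsilyl ether). F2 would be protonated at −78 °C in toluene by a chiral Lewis-acid-assisted Brønsted acid (SnCl4·BINOL, antipode matched to the substrate) to give the C4 trimethylsilyl ether of 19 F3. Brief methanolysis with citric acid would then give 19.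

Step 17. Geometric control may be lost in the enolisation/O-acylation (Z enol ester), with base-induced intramolecular aldol or C7 epimerisation as side processes at longer reaction times. The fallback replaces kinetic by thermodynamic control of the geometry, sets out from 25 and returns at 26. The acylation would be run briefly without regard to geometry, and the mixture containing the Z isomer of 26 F4 would be equilibrated by reversible thiyl-radical addition (PhSSPh cat., visible light, benzene, rt). The E enol ester, with the acyloxy group away from the bulky ring carbon, should be favoured, giving 26.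

**Further compounds**

F1 | step 11 | 6-[4-(methylsulfanyl)benzoyloxy]-4-[(tert-butyldiphenylsilyloxy)methyl]-2-(Diox-methyl)-2H-pyran-3(6H)-one | CSc1ccc(cc1)C(=O)OC1C=C(CO[Si](c2ccccc2)(c2ccccc2)C(C)(C)C)C(=O)C(O1)C[C@]3(C)OC(C)(C)O[C@@H]3C/C=C(\C)CCC=C(C)C
F2 | step 12 | bis(trimethylsilyl) compound: C7=C1 trimethylsilyl dienol ether with C4 trimethylsilyl ether | C13=C(O[Si](C)(C)C)C(CO[Si](c5ccccc5)(c5ccccc5)C(C)(C)C)=C[C@@H](O[Si](C)(C)C)[C@](C)(CCC=C(C)C)[C@H]1C[C@H]4OC(C)(C)O[C@@]4(C)C3
F3 | step 12 | C4 trimethylsilyl ether of 19 | [C@H]13C(=O)C(CO[Si](c5ccccc5)(c5ccccc5)C(C)(C)C)=C[C@@H](O[Si](C)(C)C)[C@](C)(CCC=C(C)C)[C@H]1C[C@H]4OC(C)(C)O[C@@]4(C)C3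
F4 | step 17 | Z isomer of 26 | CC(=O)C[C@H]1C(=O)C(CO[Si](c2ccccc2)(c2ccccc2)C(C)(C)C)=CC[C@](C)(CCC=C(C)C)[C@H]1/C=C\OC(=O)C=C(C)C
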